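The ring is numbered C1 (ketone), C2 (methoxy‑alkene carbon), C3 (aryl‑alkene carbon), C4 (spiro carbon), C5 (the C(OMe)Ar carbon) and C6 (epoxide CH2). C1 carries an O‑methylated carbon on either side (C2, C5), and C3 and C4 are adjacent carbons at the carbonyl oxidation state (C3 as enone β‑carbon, C4 as epoxide carbinol carbon): a masked aryl 1,2‑dione. Cutting C4–C5 and C2=C3 therefore gives racemic 1‑aryl‑1,3‑dimethoxyacetone and a 1‑aryl‑3‑siloxypropane‑1,2‑dione. One chiral dinuclear‑zinc aldol addition/condensation cascade should join them, close the cyclopentenone and set C4 and C5. Phenols are carried as TIPS ethers, the C6 oxygen as a TBS ether, exchanged later for a tosylate that the C4 hydroxyl displaces.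

Key step: step 5

Assumption: the sense of induction of the zinc catalyst cannot be predicted for this substrate pair, so a first run would settle the choice of ligand enantiomer; tert-butyldimethyl(prop-2-yn-1-yloxy)silane is taken as a catalogue compound.

Step 1
Reactants: 1 4-bromophenol
Product: 2 (4-bromophenoxy)tri(propan-2-yl)silane
Conditions: TIPSCl, imidazole, DMF, rt
Reagents that add atoms: chlorotri(propan-2-yl)silane (TIPSCl), CC(C)[Si](Cl)(C(C)C)C(C)C
Why: Imidazole-promoted O-silylation of a phenol is routine, and the bulky TIPS ether is chosen because it should survive phosphate base, zinc alkoxides and buffered HF in the later steps.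

Step 2
Reactants: 2 (4-bromophenoxy)tri(propan-2-yl)silane; 3 1,3-dimethoxypropan-2-one (2.5 equiv)
Product: 4 1,3-dimethoxy-1-{4-[tri(propan-2-yl)silyloxy]phenyl}propan-2-one (racemic)
Conditions: Pd2(dba)3 (2 mol %), Xantphos (5 mol %), K3PO4, toluene, 80 °C
Reagents that add atoms: none
Why: Buchwald–Hartwig-type palladium-catalysed α-arylation of a ketone enolate with an aryl bromide, in which the α-methoxy groups make the symmetric ketone acidic enough for the mild base K3PO4 (which spares the aryl silyl ether), the excess of 3 disfavours a second arylation, and the new benzylic centre is formed racemic, as the stereoconvergent key step requires.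

Step 3
Reactants: 2 (4-bromophenoxy)tri(propan-2-yl)silane; 5 tert-butyldimethyl(prop-2-yn-1-yloxy)silane
Product: 6 tert-butyldimethyl[(3-{4-[tri(propan-2-yl)silyloxy]phenyl}prop-2-yn-1-yl)oxy]silane
Conditions: Pd(PhCN)2Cl2 (3 mol %), t-Bu3P·HBF4 (6 mol %), CuI (2 mol %), i-Pr2NH, dioxane, rt
Reagents that add atoms: none
Why: Sonogashira coupling of a terminal alkyne with an aryl bromide, where the bulky electron-rich phosphine lets the electron-rich bromide undergo oxidative addition at room temperature and both silyl ethers are inert.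

Step 4
Reactants: 6 tert-butyldimethyl[(3-{4-[tri(propan-2-yl)silyloxy]phenyl}prop-2-yn-1-yl)oxy]silane
Product: 7 3-[tert-butyl(dimethyl)silyloxy]-1-{4-[tri(propan-2-yl)silyloxy]phenyl}propane-1,2-dione
Conditions: RuCl3·xH2O (2 mol %), NaIO4 (2.5 equiv), NaHCO3, MgSO4, EtOAc/MeCN/H2O, 0 °C
Reagents that add atoms: sodium periodate, [Na+].[O-]I(=O)(=O)=O
Why: Catalytically generated ruthenium tetroxide oxidises internal aryl alkynes to 1,2-diketones, and the bicarbonate/MgSO4 buffer, low temperature and short contact time should protect the silyl ethers and the electron-rich ring.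

Step 5
Reactants: 4 1,3-dimethoxy-1-{4-[tri(propan-2-yl)silyloxy]phenyl}propan-2-one (racemic, 1.3 equiv); 7 3-[tert-butyl(dimethyl)silyloxy]-1-{4-[tri(propan-2-yl)silyloxy]phenyl}propane-1,2-dione
Product: 10 (4R,5R)-4-{[tert-butyl(dimethyl)silyloxy]methyl}-4-hydroxy-2,5-dimethoxy-3,5-bis{4-[tri(propan-2-yl)silyloxy]phenyl}cyclopent-2-en-1-one, via open-chain aldol adduct 8 (not isolated), via ring-closed 3,4-diol 9 (not isolated)
Conditions: ProPhenol [2,6-bis{[2-(hydroxydiphenylmethyl)pyrrolidin-1-yl]methyl}-4-methylphenol] (15 mol %, enantiomer chosen for the 4R,5R enone), Et2Zn (30 mol %), 4 Å MS, THF, 0 → 40 °C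
Reagents that add atoms: none
Why: Proposed new method: the dinuclear zinc alkoxide should remove the most acidic proton of 4, the benzylic C5–H (which erases the racemic centre), giving an enolate held on zinc by chelation through the neighbouring methoxy oxygen; this attacks C4 of zinc-bound 7, the dione carbonyl that is not conjugated to the arene and hence the more electrophilic one (C4–C5 bond, adduct 8), after which C5 carries no hydrogen, so the remaining α-position C2 forms the enolate that adds to the aryl ketone C3 (diol 9), and E1cB loss of the C3 hydroxyl gives the conjugated C2=C3 enone 10. The closest known reactions are the hydroxide- or alkoxide-mediated condensation of 1,2-diketones with dialkyl ketones to racemic 4-hydroxycyclopent-2-enones and the dinuclear-zinc direct aldol additions of α-oxygenated ketones, whose enantioselective union is untested. The ring closes in the 5-(enolendo)-exo-trig mode, formally disfavoured yet the same closure by which 1,4-diketones give cyclopentenones, and the dehydration makes it irreversible. C5 and C4 are both created in the first aldol: the chiral pocket of the catalyst selects the faces of the planar enolate and of the C4 carbonyl (absolute configuration, both enantiomers of 4 converging), while the reversibility of this crowded ketone–ketone addition should let the adduct settle with the C6 arm anti to the C5 aryl before cyclisation fixes it. The step needs site selectivity in donor and acceptor, secured by pairing the most acidic C–H with the most electrophilic carbonyl, and selective dehydration, secured because the C3 hydroxyl has the acidic C2–H beside it whereas the C4 hydroxyl is separated from the ketone only by the fully substituted C5. Molecular sieves take up the water released, and the bulky silyl ether on C6 is meant to slow deprotonation at the CH2 of the dione, the most likely side reaction.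

Step 6
Reactants: 10 (4R,5R)-4-{[tert-butyl(dimethyl)silyloxy]methyl}-4-hydroxy-2,5-dimethoxy-3,5-bis{4-[tri(propan-2-yl)silyloxy]phenyl}cyclopent-2-en-1-one
Product: 11 (4R,5R)-4-hydroxy-4-(hydroxymethyl)-2,5-dimethoxy-3,5-bis{4-[tri(propan-2-yl)silyloxy]phenyl}cyclopent-2-en-1-one
Conditions: HF·pyridine, pyridine, THF, 0 °C → rt
Reagents that add atoms: none
Why: Acidic, pyridine-buffered fluoride cleaves the primary alkyl TBS ether much faster than the hindered aryl TIPS ethers (which are labile to basic, not acidic, fluoride), and the tertiary alcohol, the enone and both stereocentres are not touched.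

Step 7
Reactants: 11 (4R,5R)-4-hydroxy-4-(hydroxymethyl)-2,5-dimethoxy-3,5-bis{4-[tri(propan-2-yl)silyloxy]phenyl}cyclopent-2-en-1-one
Product: 13 (3R,4R)-4,6-dimethoxy-4,7-bis{4-[tri(propan-2-yl)silyloxy]phenyl}-1-oxaspiro[2.4]hept-6-en-5-one, via primary tosylate 12 (not isolated)
Conditions: TsCl, Et3N, Me3N·HCl (cat.), CH2Cl2, 0 °C; then DBU, 0 °C → rt
Reagents that add atoms: 4-methylbenzenesulfonyl chloride (TsCl), Cc1ccc(cc1)S(Cl)(=O)=O (its sulfonyl group is carried only by 12 and leaves again on ring closure)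
Why: Selective sulfonylation of the primary hydroxyl beside a tertiary one is followed by intramolecular Williamson etherification (3-exo-tet) by the C4 oxygen, which breaks only the C6–O bond so that C4 keeps its configuration, and closure onto the adjacent tosylate is expected to outrun retro-aldol cleavage of C4–C5.

Step 8
Reactants: 13 (3R,4R)-4,6-dimethoxy-4,7-bis{4-[tri(propan-2-yl)silyloxy]phenyl}-1-oxaspiro[2.4]hept-6-en-5-one
Product: 14 (3R,4R)-4,7-bis(4-hydroxyphenyl)-4,6-dimethoxy-1-oxaspiro[2.4]hept-6-en-5-one (CNP0504072.1)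
Conditions: TBAF, AcOH (1:1, 2.5 equiv), THF, 0 °C
Reagents that add atoms: none
Why: Fluoride cleavage of aryl silyl ethers is fast at 0 °C, and the acetic acid buffer keeps the liberated phenols protonated, which should protect the spiro-epoxide and the benzylic C5 methoxy group from phenoxide-driven side reactions.

Compound list
1 | 4-bromophenol | Oc1ccc(Br)cc1 | starting material
2 | (4-bromophenoxy)tri(propan-2-yl)silane | CC(C)[Si](Oc1ccc(Br)cc1)(C(C)C)C(C)C | intermediate
3 | 1,3-dimethoxypropan-2-one | COCC(=O)COC | starting material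
4 | 1,3-dimethoxy-1-{4-[tri(propan-2-yl)silyloxy]phenyl}propan-2-one (racemic) | COCC(=O)C(OC)c1ccc(O[Si](C(C)C)(C(C)C)C(C)C)cc1 | intermediate
5 | tert-butyldimethyl(prop-2-yn-1-yloxy)silane | C#CCO[Si](C)(C)C(C)(C)C | starting material
6 | tert-butyldimethyl[(3-{4-[tri(propan-2-yl)silyloxy]phenyl}prop-2-yn-1-yl)oxy]silane | CC(C)(C)[Si](C)(C)OCC#Cc1ccc(O[Si](C(C)C)(C(C)C)C(C)C)cc1 | intermediate
7 | 3-[tert-butyl(dimethyl)silyloxy]-1-{4-[tri(propan-2-yl)silyloxy]phenyl}propane-1,2-dione | CC(C)(C)[Si](C)(C)OCC(=O)C(=O)c1ccc(O[Si](C(C)C)(C(C)C)C(C)C)cc1 | intermediate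
8 | (2R,3R)-2-{[tert-butyl(dimethyl)silyloxy]methyl}-2-hydroxy-3,5-dimethoxy-1,3-bis{4-[tri(propan-2-yl)silyloxy]phenyl}pentane-1,4-dione (open-chain aldol adduct, not isolated) | COCC(=O)[C@@](OC)(c1ccc(O[Si](C(C)C)(C(C)C)C(C)C)cc1)[C@](O)(CO[Si](C)(C)C(C)(C)C)C(=O)c1ccc(O[Si](C(C)C)(C(C)C)C(C)C)cc1 | intermediate
9 | 4-{[tert-butyl(dimethyl)silyloxy]methyl}-3,4-dihydroxy-2,5-dimethoxy-3,5-bis{4-[tri(propan-2-yl)silyloxy]phenyl}cyclopentan-1-one (C4 and C5 configured as in 10, C2 and C3 transient and unassigned; not isolated) | COC1C(O)(c2ccc(O[Si](C(C)C)(C(C)C)C(C)C)cc2)[C@@](O)(CO[Si](C)(C)C(C)(C)C)[C@](OC)(c2ccc(O[Si](C(C)C)(C(C)C)C(C)C)cc2)C1=O | intermediate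
10 | (4R,5R)-4-{[tert-butyl(dimethyl)silyloxy]methyl}-4-hydroxy-2,5-dimethoxy-3,5-bis{4-[tri(propan-2-yl)silyloxy]phenyl}cyclopent-2-en-1-one (C4 hydroxyl cis to the C5 aryl, siloxymethyl arm cis to the C5 methoxy) | COC1=C(c2ccc(O[Si](C(C)C)(C(C)C)C(C)C)cc2)[C@@](O)(CO[Si](C)(C)C(C)(C)C)[C@](OC)(c2ccc(O[Si](C(C)C)(C(C)C)C(C)C)cc2)C1=O | intermediate
11 | (4R,5R)-4-hydroxy-4-(hydroxymethyl)-2,5-dimethoxy-3,5-bis{4-[tri(propan-2-yl)silyloxy]phenyl}cyclopent-2-en-1-one | COC1=C(c2ccc(O[Si](C(C)C)(C(C)C)C(C)C)cc2)[C@@](O)(CO)[C@](OC)(c2ccc(O[Si](C(C)C)(C(C)C)C(C)C)cc2)C1=O | intermediate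
12 | (4R,5R)-4-hydroxy-2,5-dimethoxy-4-[(4-methylbenzenesulfonyloxy)methyl]-3,5-bis{4-[tri(propan-2-yl)silyloxy]phenyl}cyclopent-2-en-1-one (primary tosylate, not isolated) | COC1=C(c2ccc(O[Si](C(C)C)(C(C)C)C(C)C)cc2)[C@@](O)(COS(=O)(=O)c2ccc(C)cc2)[C@](OC)(c2ccc(O[Si](C(C)C)(C(C)C)C(C)C)cc2)C1=O | intermediate
13 | (3R,4R)-4,6-dimethoxy-4,7-bis{4-[tri(propan-2-yl)silyloxy]phenyl}-1-oxaspiro[2.4]hept-6-en-5-one | COC1=C(c2ccc(O[Si](C(C)C)(C(C)C)C(C)C)cc2)[C@@]2(CO2)[C@](OC)(c2ccc(O[Si](C(C)C)(C(C)C)C(C)C)cc2)C1=O | intermediate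
14 | (3R,4R)-4,7-bis(4-hydroxyphenyl)-4,6-dimethoxy-1-oxaspiro[2.4]hept-6-en-5-one (epoxide oxygen cis to the aryl on the neighbouring carbon, epoxide CH2 cis to its methoxy) | COC1=C(c2ccc(O)cc2)[C@@]2(CO2)[C@](OC)(c2ccc(O)cc2)C1=O | target

Total step count: 8
Longest linear sequence: 7 steps (1 → 2 → 6 → 7 → 10 → 11 → 13 → 14; steps 1, 3, 4, 5, 6, 7, 8)

Steps most likely to fail

Step 5 (proposed new method). The cascade may fail in four ways: deprotonation at the CH2 of the dione with self-condensation, enolate formation of 4 at C2 instead of C5, weak facial discrimination in the crowded ketone–ketone addition, or arrest before dehydration when the released water deactivates the zinc alkoxide. The fallback gives up catalyst control and uses the known achiral chemistry. It sets out from 4 and 7, which are condensed with catalytic potassium tert-butoxide in THF/t-BuOH at 0 °C (alkoxide-mediated 1,2-diketone/ketone condensation to a 4-hydroxycyclopent-2-enone). Both mirror-image series should then form: beside 8 and 9 their enantiomers, the (2S,3S)-open-chain aldol adduct F1 and the mirror-image ring-closed 3,4-diol F2, and as product the racemate, 10 together with the (4S,5S)-enantiomer of the cyclopentenone F3. Preparative chromatography on a chiral stationary phase would then remove F3, and the route is rejoined at 10.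

Step 2. The arylation may suffer from a second arylation at the now more acidic benzylic position, base-induced self-condensation of the dialkoxy ketone, or catalyst inhibition by the chelating enolate. The fallback sets out from 2 and builds the ketone by alkene oxidation instead of enolate coupling. Suzuki–Miyaura coupling of 2 with commercial (E)-2-(3-methoxyprop-1-en-1-yl)-4,4,5,5-tetramethyl-1,3,2-dioxaborolane (Pd(dppf)Cl2, K3PO4, dioxane/water) should give (E)-[4-(3-methoxyprop-1-en-1-yl)phenoxy]tri(propan-2-yl)silane F4. Epoxidation with mCPBA/NaHCO3 in CH2Cl2 should give racemic trans-2-(methoxymethyl)-3-{4-[tri(propan-2-yl)silyloxy]phenyl}oxirane F5. Methanol with catalytic PPTS should open this at the benzylic carbon to 1,3-dimethoxy-1-{4-[tri(propan-2-yl)silyloxy]phenyl}propan-2-ol F6, whose configuration is of no consequence. Dess–Martin oxidation of the secondary alcohol then returns to the route at 4.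

Step 4. The oxidation may over-run to C–C cleavage of the dione, attack the electron-rich ring, or strip the primary silyl ether. The fallback sets out from 6 and reaches the dione through a diol instead of direct alkyne oxidation. Semi-hydrogenation over Lindlar catalyst (H2, quinoline) should give (Z)-tert-butyldimethyl[(3-{4-[tri(propan-2-yl)silyloxy]phenyl}prop-2-en-1-yl)oxy]silane F7. Upjohn dihydroxylation (cat. K2OsO4, NMO, acetone/water) should give racemic erythro-3-[tert-butyl(dimethyl)silyloxy]-1-{4-[tri(propan-2-yl)silyloxy]phenyl}propane-1,2-diol F8. A double Swern oxidation ((COCl)2, DMSO, Et3N, −78 °C), which avoids glycol cleavage, then returns to the route at 7.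

Further compounds
F1 | step 5 | (2S,3S)-2-{[tert-butyl(dimethyl)silyloxy]methyl}-2-hydroxy-3,5-dimethoxy-1,3-bis{4-[tri(propan-2-yl)silyloxy]phenyl}pentane-1,4-dione (mirror image of 8) | COCC(=O)[C@](OC)(c1ccc(O[Si](C(C)C)(C(C)C)C(C)C)cc1)[C@@](O)(CO[Si](C)(C)C(C)(C)C)C(=O)c1ccc(O[Si](C(C)C)(C(C)C)C(C)C)cc1
F2 | step 5 | mirror image of ring-closed 3,4-diol 9 (C2 and C3 unassigned) | COC1C(O)(c2ccc(O[Si](C(C)C)(C(C)C)C(C)C)cc2)[C@](O)(CO[Si](C)(C)C(C)(C)C)[C@@](OC)(c2ccc(O[Si](C(C)C)(C(C)C)C(C)C)cc2)C1=O
F3 | step 5 | (4S,5S)-4-{[tert-butyl(dimethyl)silyloxy]methyl}-4-hydroxy-2,5-dimethoxy-3,5-bis{4-[tri(propan-2-yl)silyloxy]phenyl}cyclopent-2-en-1-one (mirror image of 10) | COC1=C(c2ccc(O[Si](C(C)C)(C(C)C)C(C)C)cc2)[C@](O)(CO[Si](C)(C)C(C)(C)C)[C@@](OC)(c2ccc(O[Si](C(C)C)(C(C)C)C(C)C)cc2)C1=O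
F4 | step 2 | (E)-[4-(3-methoxyprop-1-en-1-yl)phenoxy]tri(propan-2-yl)silane | COC/C=C/c1ccc(O[Si](C(C)C)(C(C)C)C(C)C)cc1
F5 | step 2 | trans-2-(methoxymethyl)-3-{4-[tri(propan-2-yl)silyloxy]phenyl}oxirane (racemic, one enantiomer written) | COC[C@H]1O[C@@H]1c1ccc(O[Si](C(C)C)(C(C)C)C(C)C)cc1
F6 | step 2 | 1,3-dimethoxy-1-{4-[tri(propan-2-yl)silyloxy]phenyl}propan-2-ol (racemic, configuration not relevant) | COCC(O)C(OC)c1ccc(O[Si](C(C)C)(C(C)C)C(C)C)cc1
F7 | step 4 | (Z)-tert-butyldimethyl[(3-{4-[tri(propan-2-yl)silyloxy]phenyl}prop-2-en-1-yl)oxy]silane | CC(C)(C)[Si](C)(C)OC/C=C\c1ccc(O[Si](C(C)C)(C(C)C)C(C)C)cc1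
F8 | step 4 | erythro-3-[tert-butyl(dimethyl)silyloxy]-1-{4-[tri(propan-2-yl)silyloxy]phenyl}propane-1,2-diol (racemic, one enantiomer written) | CC(C)(C)[Si](C)(C)OC[C@H](O)[C@H](O)c1ccc(O[Si](C(C)C)(C(C)C)C(C)C)cc1
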